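## Structural features

The target is a (2S)-flavanone: benzene ring A is fused to ring C (O1–C2–C3–C4(=O)–C4a–C8a), and ring B is attached to C2 through C1'. C2 is the only stereocentre; it is benzylic, bonded to O1 and β to the C4 ketone, and has no neighbouring stereocentre, so it must be set by absolute control. Ring A carries a hydroxyl at C7 and a prenyl (3-methylbut-2-enyl) group at C8; ring B is a 3',4'-catechol with a prenyl group at C5'. Each prenyl group is bonded through its CH2 to a carbon ortho to exactly one phenolic oxygen (C8 beside O7, C5' beside O4'). That is the pattern left by an oxygen-to-carbon [3,3] shift of a 1,1-dimethylallyl aryl ether, and it is the feature the key step uses. O3' has no such role and is the only oxygen that needs a separate mask. The fragile points are C2 (epimerised by reversible opening of ring C, most easily under base once the 4'-hydroxyl is free), the two trisubstituted alkenes (no hydrogenation, no strong acid beside a phenol) and the catechol (air-sensitive under base). The real difficulty is selectivity rather than size: the absolute configuration at C2, C8 against C6 on ring A, and O3' against O4' on ring B.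

## Logic of the disconnections

20 ⇒ 19. No skeletal bond is cut; O3'–H is traded for O3'–Si. The reason is that the last operation should touch no carbon and run near neutrality at low temperature. The gain is that the catechol stays masked through all earlier steps. The forward step must remove silicon without building up a phenoxide of the 4'-hydroxyflavanone and without acid strong enough to close a prenyl group onto a phenol.

19 ⇒ 15 (through 18, 17 and 16). The C8–CH2 and C5'–CH2 bonds are cut, and each allyl unit is reattached through its tertiary carbon to O7 and O4'. The reason is that each prenyl group has one ortho oxygen, so both C–C bonds can come from [3,3] shifts. The gain is that two C–C bonds at crowded aromatic positions become two ether bonds, and the free 7- and 4'-hydroxyls, which endanger C2, do not exist before this point. The forward step must choose C8 over C6 on ring A, must not ionise either ether, and must run in a neutral medium.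

15 ⇒ 5 + 14. The C2–C1' bond is cut. The reason is that the only stereocentre lies on this bond, and the cut gives two halves of similar size with ring C and the ketone already present in 5. The gain is that the stereochemical problem becomes the face selectivity of one catalytic aryl transfer to a flat enone. The forward step needs a chiral catalyst that adds the aryl group of 14 to one face of C2=C3 of 5 without opening ring C, hydrolysing the silyl ether or disturbing the tertiary allyl ethers.

5 ⇒ 4 ⇒ 3 + 2. The vinyl group is taken back to an ethynyl group, then O7–C(quaternary) is cut. The reason is that a tertiary propargylic ester couples with a phenoxide at its tertiary carbon under copper catalysis, whereas a tertiary allylic electrophile does not do so cleanly. The gain is a purchased chromone and an electrophile shared with the other branch. The hydrogenation must stop at the alkene and leave C2=C3 of the pyranone.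

14 ⇒ 11 (through 13 and 12). The C1'–B bond is replaced by C1'–Br. The reason is that the boron group is best introduced last on ring B, after all oxygen chemistry. The gain is a stable aryl bromide as the carrier of ring B. The forward step needs halogen–metal exchange at low temperature and a work-up mild enough for the tertiary allyl ether.

11 ⇒ 10 ⇒ 9. The alkene is taken back to the alkyne, then O3'–Si is cut. The reason is the same etherification logic as on ring A. The gain is a simple phenol. Silylation must come only after O4' is alkylated, so that no phenoxide sits beside the silyl ether and the silyl group cannot change oxygen.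

9 ⇒ 7 (through 8). The C3'–O bond is cut and the oxygen is replaced by a formyl carbon. The reason is that in 7 the two future oxygens of ring B are different functional groups, so their assignment is unambiguous. The gain is a regiochemically defined ring B. The forward step needs aryl migration in a peracid oxidation, run while the side chain is still an alkyne, which a peracid attacks only slowly.

7 ⇒ 6 + 2. The O4'–C(quaternary) bond is cut. The reason is that it is the same etherification as on ring A, so both branches draw on 2. The gain is a purchased aldehyde. The acidic, hydrogen-bonded phenol of 6 must be etherified in the presence of the aldehyde.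

2 ⇒ 1. The O–C(acyl) bond is cut. The reason is that 1 is not an electrophile, whereas 2 ionises under copper catalysis. The gain is a purchased alcohol, and one batch of 2 feeds both etherifications. The forward step must acylate a hindered tertiary alcohol cleanly and deliver 2 cold and dry, since it is labile to moisture.

## Other disconnections considered

Alternative 1: The cut is O1–C8a. In the forward direction the bromo anti-1,3-diol A2 would be closed by CuI, a 1,10-phenanthroline ligand and Cs2CO3, the C2 hydroxyl displacing bromine at C8a to give the (2S,4S)-flavan-4-ol A1.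
- In its favour: only the C2 hydroxyl can reach C8a in a six-membered ring, since the C4 hydroxyl would have to form a four-membered ring. The C2–O bond is never broken, so the configuration is carried over unchanged. The position of bromine fixes the ring A substitution pattern.
- Against it here: the bromide in A2 is flanked on both sides (C8 prenyl, C4a side chain), so the hot basic coupling is demanding. A2 needs two stereocentres, of which C4 is destroyed by the oxidation that must follow. Three methoxymethyl ethers must then come off under acid, next to two prenyl groups that can cyclise onto the liberated phenols.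
- Comparison: on ring A regiochemistry this plan is the better one, because nothing depends on a C6/C8 preference. On the safety of C2 during ring formation it is at least the equal of the chosen plan. On mechanism it relies on a hindered metal-mediated C–O coupling, where the chosen plan relies on a concerted thermal shift. On step economy it is clearly worse (prenylated aryl bromide, anti diol, oxidation, acidic triple deprotection).

Alternative 2: The cut is C4–C4a. In the forward direction the (S)-acid A4 would be converted by 1-chloro-N,N,2-trimethylpropenylamine into the acid chloride A5, which Sc(OTf)3 and a hindered pyridine would close onto C4a to give flavanone A3.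
- In its favour: C4a is the only free position ortho to O1 and is para to O7, so the site of acylation is not in doubt. The ketone arrives at the correct oxidation level.
- Against it here: A5 has an aryloxide β to the acyl group and can lose it by elimination. The Lewis acid can ionise the benzylic C2–O1 bond, which would cost configuration. Two nucleophilic trisubstituted alkenes compete for the acylating species. A4 itself needs an enantioselective C2–O1 bond formation with a hindered phenol. The two acetates of A3 must later be removed under conditions that again threaten C2.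
- Comparison: on oxidation level and on ring A regiochemistry it equals or betters the chosen plan. On chemoselectivity in the key step and on protection of C2 it is weaker. The route to A4 is longer than the route to 15.

Alternative 3: The cuts are C3–C4 and O1–C2. In the forward direction a chiral imidodiphosphorimidate acid would ionise acetal A7 to the α-methoxy ortho-quinone methide A9, which would add styrene A8 in a hetero-Diels–Alder reaction to give the 2,4-cis-4-methoxyflavan A6.
- In its favour: it is the most convergent plan. Two bonds, ring C and C2 are formed in one catalytic asymmetric step from two halves of similar size.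
- Against it here: A7 has a free phenol next to a prenyl group and would meet a very strong acid, so chroman formation competes. The prenyl alkenes of A7 and A8 are themselves electron-rich partners for A9. The electron-rich styrene A8 can oligomerise under acid. The C4 stereocentre is made only to be destroyed, since the methoxy group must be oxidised to the ketone beside two prenyl groups before three silyl ethers are removed.
- Comparison: on convergence and bond-forming efficiency in the key step it is the better plan. On catalyst control of C2 it is the equal of the chosen plan. On compatibility with the prenyl groups and on the number of steps after the key step it is weaker.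

Key step: step 10

Remarks on the chemistry (assumptions):

- Ring B is grown from 5-bromo-2-hydroxybenzaldehyde and not from a monosilylated 4-bromocatechol. The two hydroxyls of 4-bromocatechol differ too little for a regioselective monosilylation, and under the amidine base of the etherification a silyl group next to a phenoxide would migrate between the two oxygens. In the route below the formyl carbon marks the future O3' until O4' is etherified.
- Trifluoroacetate 2 is made once in step 1 as a cold acetonitrile solution and divided at once between the two etherifications (steps 2 and 4), which are run side by side.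
- Assumption for step 9: the (S,S) antipode of the diene ligand is taken to deliver the aryl group to the face that gives (2S), by analogy with additions to cyclohex-2-enone. The sense should be confirmed on the first sample of 15, and the (R,R) ligand is used if it proves opposite.
- Assumption for step 10: the electron-rich, more crowded ring B ether is expected to rearrange first, and intermediates 16–18 are numbered on that basis. The order of the two shifts does not affect the product.

## Route

Step 1
Reactants: 1 2-methylbut-3-yn-2-ol
Product: 2 2-methylbut-3-yn-2-yl trifluoroacetate (kept as a cold MeCN solution)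
Conditions: (CF3CO)2O, DBU, MeCN, −5 to 0 °C; solution used directly in two portions
Reagents that add atoms: trifluoroacetic anhydride, O=C(OC(=O)C(F)(F)F)C(F)(F)F
Why: O-Acylation of a tertiary propargylic alcohol by an anhydride in the presence of an amidine base, which gives the activated ester needed for the copper-catalysed etherifications. The ester is labile to moisture, so it is made once at 0 °C and used without concentration in steps 2 and 4.

Step 2
Reactants: 3 7-hydroxychromone; 2 2-methylbut-3-yn-2-yl trifluoroacetate
Product: 4 7-(2-methylbut-3-yn-2-yloxy)chromone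
Conditions: 2 (MeCN solution from step 1), DBU, CuCl2·2H2O (1 mol %), MeCN, 0 °C
Reagents that add atoms: none
Why: Copper-catalysed propargylic etherification of a phenol, in which the tertiary propargylic trifluoroacetate is activated as a copper acetylide/allenylidene species and captured by the phenoxide at the tertiary carbon. Acidic phenols such as 3 are the best substrates, and DBU at 0 °C should not open the pyranone.

Step 3
Reactants: 4 7-(2-methylbut-3-yn-2-yloxy)chromone
Product: 5 7-(2-methylbut-3-en-2-yloxy)chromone
Conditions: H2 (1 atm), Pd/CaCO3–Pb(OAc)2 (Lindlar catalyst), quinoline, EtOAc, rt, stopped after 1 equiv of H2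
Reagents that add atoms: none
Why: Lindlar semihydrogenation of a terminal alkyne to the vinyl group. The poisoned catalyst should leave the vinylogous-ester C2=C3 bond of the chromone untouched, and quinoline plus uptake control guard against over-reduction.

Step 4
Reactants: 6 5-bromo-2-hydroxybenzaldehyde; 2 2-methylbut-3-yn-2-yl trifluoroacetate
Product: 7 5-bromo-2-(2-methylbut-3-yn-2-yloxy)benzaldehyde
Conditions: 2 (MeCN solution from step 1), DBU, CuCl2·2H2O (1 mol %), MeCN, 0 °C
Reagents that add atoms: none
Why: The same copper-catalysed propargylic etherification as in step 2. The phenol of 6 is para to bromine, so the ether is placed on the future O4' without ambiguity, and the aldehyde is inert to the conditions.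

Step 5
Reactants: 7 5-bromo-2-(2-methylbut-3-yn-2-yloxy)benzaldehyde
Product: 9 5-bromo-2-(2-methylbut-3-yn-2-yloxy)phenol, via aryl formate 8 (not isolated)
Conditions: mCPBA, CH2Cl2, 0 °C to rt; aq. NaHCO3 wash; then K2CO3 (cat.), MeOH, 0 °C
Reagents that add atoms: meta-chloroperoxybenzoic acid, OOC(=O)c1cccc(Cl)c1
Why: Baeyer–Villiger (Dakin-type) oxidation of an ortho-alkoxybenzaldehyde, in which the electron-rich aryl group migrates in the Criegee adduct to give formate 8, followed by mild methanolysis to the phenol. The step is placed before the semihydrogenation because the alkyne and the aryl bromide are inert to the peracid at this temperature, whereas an alkene would not be reliably so.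

Step 6
Reactants: 9 5-bromo-2-(2-methylbut-3-yn-2-yloxy)phenol
Product: 10 [5-bromo-2-(2-methylbut-3-yn-2-yloxy)phenoxy](tert-butyl)dimethylsilane
Conditions: TBSCl, imidazole, DMF, rt
Reagents that add atoms: tert-butyldimethylsilyl chloride, CC(C)(C)[Si](C)(C)Cl
Why: Standard silylation of a phenol. Because O4' is already alkylated, no neighbouring phenoxide exists and the silyl group cannot migrate.

Step 7
Reactants: 10 [5-bromo-2-(2-methylbut-3-yn-2-yloxy)phenoxy](tert-butyl)dimethylsilane
Product: 11 [5-bromo-2-(2-methylbut-3-en-2-yloxy)phenoxy](tert-butyl)dimethylsilane
Conditions: H2 (1 atm), Pd/CaCO3–Pb(OAc)2 (Lindlar catalyst), quinoline, EtOAc, rt, stopped after 1 equiv of H2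
Reagents that add atoms: none
Why: Lindlar semihydrogenation of the terminal alkyne. The poisoned catalyst should leave the aryl bromide and the silyl ether untouched.

Step 8
Reactants: 11 [5-bromo-2-(2-methylbut-3-en-2-yloxy)phenoxy](tert-butyl)dimethylsilane
Product: 14 [3-(tert-butyldimethylsilyloxy)-4-(2-methylbut-3-en-2-yloxy)phenyl]boronic acid, via aryllithium 12 (not isolated), via lithium aryltriisopropoxyborate 13 (not isolated)
Conditions: n-BuLi, THF, −78 °C; B(OiPr)3, −78 to 0 °C; AcOH, H2O, 0 °C
Reagents that add atoms: triisopropyl borate, CC(C)OB(OC(C)C)OC(C)C; water, O; n-butyllithium, [Li]CCCC (its lithium is found in 12 and 13 only)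
Why: Bromine–lithium exchange followed by trapping with a trialkyl borate and hydrolysis of the ate complex. The lithium is meta to the silyloxy group, so no silyl shift to carbon is possible, and the acetic acid quench is mild enough for the tertiary allyl ether.

Step 9
Reactants: 5 7-(2-methylbut-3-en-2-yloxy)chromone; 14 [3-(tert-butyldimethylsilyloxy)-4-(2-methylbut-3-en-2-yloxy)phenyl]boronic acid
Product: 15 (2S)-3'-(tert-butyldimethylsilyloxy)-7,4'-bis(2-methylbut-3-en-2-yloxy)flavanone
Conditions: [RhCl(C2H4)2]2 (2.5 mol %), (S,S)-2,5-diphenylbicyclo[2.2.2]octa-2,5-diene (5.5 mol %), aq. KOH (0.2 equiv), toluene–H2O, 35 °C, 14 (2 equiv)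
Reagents that add atoms: none
Why: Rhodium-catalysed asymmetric conjugate addition of an arylboronic acid to a chromone (Hayashi–Miyaura type): transmetallation gives an aryl–rhodium diene complex that carbometallates C2=C3, and protonolysis of the oxa-π-allyl releases the flavanone. C2 is set by the C2-symmetric diene, which leaves one enantiotopic face of the enone open to the aryl group. The substoichiometric base and mild temperature are meant to limit retro-oxa-Michael opening of the product.

Step 10
Reactants: 15 (2S)-3'-(tert-butyldimethylsilyloxy)-7,4'-bis(2-methylbut-3-en-2-yloxy)flavanone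
Product: 19 (2S)-3'-(tert-butyldimethylsilyloxy)-7,4'-dihydroxy-8,5'-bis(3-methylbut-2-enyl)flavanone, via ring B ortho-dienone 16 (not isolated), via 5'-prenyl monophenol 17 (not isolated), via ring A ortho-dienone 18 (not isolated)
Conditions: degassed o-xylene, 130 °C, Ar, sealed base-washed glass
Reagents that add atoms: none
Why: A twofold aromatic Claisen rearrangement, that is, two thermal [3,3]-sigmatropic shifts of aryl 1,1-dimethylallyl ethers in one flask. In each ether a chair-like six-membered transition state breaks the O–C(CH3)2 bond while the terminal CH2 bonds to the ortho carbon, so the gem-dimethyl carbon becomes the alkene terminus of a normal prenyl group, and the ortho-dienones 16 and 18 enolise to the phenols 17 and 19. The closest known reaction type is the ortho-Claisen rearrangement of reverse-prenyl aryl ethers to ortho-prenylphenols, which the gem-dimethyl group allows near 130 °C. No ring is closed and no lasting stereocentre is made, since the sp3 carbons of 16 and 18 disappear on enolisation, and the neutral, aprotic, amine-free medium should leave C2 untouched. Site selectivity is needed on ring A only: on ring B, C3' carries the silyloxy group and a shift to it is reversible and unproductive, so C5' is the only terminus that leads to a phenol. On ring A the O1–C8a=C4a–C4=O vinylogous ester favours the Kekulé form with a C7=C8 double bond, so the shift should prefer C8 over C6, as it does in 7-allyloxy-chromones and -coumarins. Ionisation of the tertiary ethers to phenol and isoprene is held back by acid-free glass and solvent.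

Step 11
Reactants: 19 (2S)-3'-(tert-butyldimethylsilyloxy)-7,4'-dihydroxy-8,5'-bis(3-methylbut-2-enyl)flavanone
Product: 20 (2S)-7,3',4'-trihydroxy-8,5'-bis(3-methylbut-2-enyl)flavanone (CNP0315050.1)
Conditions: Bu4NF, AcOH (1.2 equiv per fluoride), THF, 0 °C, Ar
Reagents that add atoms: none
Why: Fluoride-induced cleavage of a phenolic silyl ether. Acetic acid keeps the medium near neutral so that no phenoxide of the 4'-hydroxyflavanone builds up (which would open ring C and racemise C2), and the mixture is not acidic enough to cyclise the prenyl groups onto the phenols.

## Compound list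

1 | 2-methylbut-3-yn-2-ol | CC(C)(O)C#C | starting material
2 | 2-methylbut-3-yn-2-yl trifluoroacetate | CC(C)(C#C)OC(=O)C(F)(F)F | intermediate
3 | 7-hydroxychromone (7-hydroxy-4H-chromen-4-one) | O=c1ccoc2cc(O)ccc12 | starting material
4 | 7-(2-methylbut-3-yn-2-yloxy)chromone | O=c1ccoc2cc(OC(C)(C)C#C)ccc12 | intermediate
5 | 7-(2-methylbut-3-en-2-yloxy)chromone | O=c1ccoc2cc(OC(C)(C)C=C)ccc12 | intermediate
6 | 5-bromo-2-hydroxybenzaldehyde | O=Cc1cc(Br)ccc1O | starting material
7 | 5-bromo-2-(2-methylbut-3-yn-2-yloxy)benzaldehyde | O=Cc1cc(Br)ccc1OC(C)(C)C#C | intermediate
8 | 5-bromo-2-(2-methylbut-3-yn-2-yloxy)phenyl formate | O=COc1cc(Br)ccc1OC(C)(C)C#C | intermediate (not isolated)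
9 | 5-bromo-2-(2-methylbut-3-yn-2-yloxy)phenol | Oc1cc(Br)ccc1OC(C)(C)C#C | intermediate
10 | [5-bromo-2-(2-methylbut-3-yn-2-yloxy)phenoxy](tert-butyl)dimethylsilane | CC(C)(C)[Si](C)(C)Oc1cc(Br)ccc1OC(C)(C)C#C | intermediate
11 | [5-bromo-2-(2-methylbut-3-en-2-yloxy)phenoxy](tert-butyl)dimethylsilane | CC(C)(C)[Si](C)(C)Oc1cc(Br)ccc1OC(C)(C)C=C | intermediate
12 | [3-(tert-butyldimethylsilyloxy)-4-(2-methylbut-3-en-2-yloxy)phenyl]lithium | [Li]c1ccc(OC(C)(C)C=C)c(O[Si](C)(C)C(C)(C)C)c1 | intermediate (not isolated)
13 | lithium [3-(tert-butyldimethylsilyloxy)-4-(2-methylbut-3-en-2-yloxy)phenyl]triisopropoxyborate | [Li+].CC(C)O[B-](OC(C)C)(OC(C)C)c1ccc(OC(C)(C)C=C)c(O[Si](C)(C)C(C)(C)C)c1 | intermediate (not isolated)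
14 | [3-(tert-butyldimethylsilyloxy)-4-(2-methylbut-3-en-2-yloxy)phenyl]boronic acid | OB(O)c1ccc(OC(C)(C)C=C)c(O[Si](C)(C)C(C)(C)C)c1 | intermediate
15 | (2S)-3'-(tert-butyldimethylsilyloxy)-7,4'-bis(2-methylbut-3-en-2-yloxy)flavanone | C=CC(C)(C)Oc1ccc([C@@H]2CC(=O)c3ccc(OC(C)(C)C=C)cc3O2)cc1O[Si](C)(C)C(C)(C)C | intermediate (precursor of the key step)
16 | ring B ortho-dienone: (2S)-2-[5-(tert-butyldimethylsilyloxy)-3-(3-methylbut-2-enyl)-4-oxocyclohexa-1,5-dien-1-yl]-7-(2-methylbut-3-en-2-yloxy)chroman-4-one, either configuration at the sp3 ring carbon | O=C1C(O[Si](C)(C)C(C)(C)C)=CC([C@@H]2CC(=O)c3ccc(OC(C)(C)C=C)cc3O2)=CC1CC=C(C)C | intermediate (not isolated)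
17 | (2S)-3'-(tert-butyldimethylsilyloxy)-4'-hydroxy-7-(2-methylbut-3-en-2-yloxy)-5'-(3-methylbut-2-enyl)flavanone | CC(C)=CCc1cc([C@@H]2CC(=O)c3ccc(OC(C)(C)C=C)cc3O2)cc(O[Si](C)(C)C(C)(C)C)c1O | intermediate (not isolated)
18 | ring A ortho-dienone: (2S)-2-[3-(tert-butyldimethylsilyloxy)-4-hydroxy-5-(3-methylbut-2-enyl)phenyl]-8-(3-methylbut-2-enyl)-2,3-dihydro-8H-chromene-4,7-dione, either configuration at C8 | CC(C)=CCc1cc([C@@H]2CC(=O)C3=C(O2)C(CC=C(C)C)C(=O)C=C3)cc(O[Si](C)(C)C(C)(C)C)c1O | intermediate (not isolated)
19 | (2S)-3'-(tert-butyldimethylsilyloxy)-7,4'-dihydroxy-8,5'-bis(3-methylbut-2-enyl)flavanone | CC(C)=CCc1cc([C@@H]2CC(=O)c3ccc(O)c(CC=C(C)C)c3O2)cc(O[Si](C)(C)C(C)(C)C)c1O | intermediate (product of the key step)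
20 | (2S)-7,3',4'-trihydroxy-8,5'-bis(3-methylbut-2-enyl)flavanone (CNP0315050.1) | CC(C)=CCc1cc([C@@H]2CC(=O)c3ccc(O)c(CC=C(C)C)c3O2)cc(O)c1O | target

## Step count and least certain steps

Total: 11 steps. Longest linear sequence: 9 steps (steps 1 and 4 to 11, from 1 to 20); the ring A branch (steps 2 and 3) joins at step 9.

**Step 10 (key step).** Three things may go wrong. The shift on ring A may go partly to C6, because bond fixation in the saturated ring C of a flavanone is weaker than in a pyranone. A tertiary allyl ether may ionise and lose isoprene once phenols appear in the hot solution. C2 may erode through reversible opening of ring C at 130 °C once the 4'-hydroxyl is free. Adding Eu(fod)3 to lower the temperature would change the conditions only. The fallback moves the ring A shift to the chromone stage; it sets out from 5 and comes back to the route at 20, at a cost of two extra steps. Compound 5 is heated alone (o-xylene, 130 °C), where the fully conjugated pyranone fixes the C7=C8 bond more firmly, and should give 7-hydroxy-8-(3-methylbut-2-enyl)chromone F1. Silylation (TIPSCl, imidazole, DMF) should give 8-(3-methylbut-2-enyl)-7-(triisopropylsilyloxy)chromone F2. Addition of 14 under the catalyst of step 9 should give (2S)-3'-(tert-butyldimethylsilyloxy)-4'-(2-methylbut-3-en-2-yloxy)-8-(3-methylbut-2-enyl)-7-(triisopropylsilyloxy)flavanone F3. Heating F3, in which only the ring B ether with its single free ortho position can rearrange, should give (2S)-3'-(tert-butyldimethylsilyloxy)-4'-hydroxy-8,5'-bis(3-methylbut-2-enyl)-7-(triisopropylsilyloxy)flavanone F4. Bu4NF/AcOH then removes both silyl groups and returns the route at 20.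

**Step 9.** What may go wrong: insufficient facial selectivity with this electron-rich boronic acid, or the wrong sense for the chosen ligand antipode; base-induced opening of ring C of the product with loss of configuration; protodeboronation of 14; hydrolysis of the silyl ether by the aqueous base. The last would be harmless, since the free 3'-phenol can be carried through step 10 and gives 20 directly. The fallback replaces asymmetric catalysis by kinetic resolution; it sets out from 5 and 14 and comes back to the route at 15, at the cost of half the material. Addition of 14 to 5 with the achiral monovalent rhodium complex [Rh(OH)(cod)]2 (cod = cycloocta-1,5-diene) in dioxane–water, without added base, should give racemic 3'-(tert-butyldimethylsilyloxy)-7,4'-bis(2-methylbut-3-en-2-yloxy)flavanone F5. Asymmetric transfer hydrogenation (HCO2H/Et3N) with the antipode of RuCl(p-cymene)(TsDPEN) that reduces the (2R) ketone faster should convert that enantiomer into (2R,4R)-3'-(tert-butyldimethylsilyloxy)-7,4'-bis(2-methylbut-3-en-2-yloxy)flavan-4-ol F6. The unreacted (2S) ketone, which is 15, is then separated from F6 by chromatography.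

**Step 5.** What may go wrong: hydride migration in place of aryl migration, because the bulky tertiary alkoxy group may twist out of conjugation and lower the migratory aptitude of the ring; acid-promoted loss of the propargylic ether. The fallback avoids both the aldehyde and any phenoxide next to silicon; it sets out from purchased catechol F7, taken in place of 6, and comes back to the route at 11, so that steps 4 to 7 are bypassed. Monosilylation of F7 (TBSCl, 1 equiv, imidazole) should give 2-(tert-butyldimethylsilyloxy)phenol F8. Bromination with N-bromosuccinimide (MeCN, 0 °C), directed para to the free hydroxyl, should give 4-bromo-2-(tert-butyldimethylsilyloxy)phenol F9. Purchased 2-methylbut-3-en-2-ol F10 with Cl3CCN and catalytic DBU should give 2-methylbut-3-en-2-yl 2,2,2-trichloroacetimidate F11. F11 then alkylates the phenol of F9 under catalytic BF3·OEt2 (cyclohexane–CH2Cl2, −20 °C), where no phenoxide is formed and the silyl group cannot migrate, and should give 11. This sequence is not shorter than the main route once the imidate is counted, and the acid-catalysed tertiary alkylation is less dependable than the copper-catalysed etherification.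

**Step 11.** What may go wrong: formation of a phenoxide of the 4'-hydroxyflavanone, leading to opening of ring C and racemisation of C2; air oxidation of the free catechol. The fallback reverses the order of the last two operations; it sets out from 15 and comes back to the route at 20 with the same number of steps. Bu4NF/AcOH on 15, which has no 4'- or 7-hydroxyl and so no such pathway, should give (2S)-3'-hydroxy-7,4'-bis(2-methylbut-3-en-2-yloxy)flavanone F12. Heating F12 as in step 10 should rearrange both ethers in the same two stages and give 20 directly from a neutral thermal reaction.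

## Further compounds

F1 | step 10 | 7-hydroxy-8-(3-methylbut-2-enyl)chromone | O=c1ccoc2c(CC=C(C)C)c(O)ccc12
F2 | step 10 | 8-(3-methylbut-2-enyl)-7-(triisopropylsilyloxy)chromone | O=c1ccoc2c(CC=C(C)C)c(O[Si](C(C)C)(C(C)C)C(C)C)ccc12
F3 | step 10 | (2S)-3'-(tert-butyldimethylsilyloxy)-4'-(2-methylbut-3-en-2-yloxy)-8-(3-methylbut-2-enyl)-7-(triisopropylsilyloxy)flavanone | C=CC(C)(C)Oc1ccc([C@@H]2CC(=O)c3ccc(O[Si](C(C)C)(C(C)C)C(C)C)c(CC=C(C)C)c3O2)cc1O[Si](C)(C)C(C)(C)C
F4 | step 10 | (2S)-3'-(tert-butyldimethylsilyloxy)-4'-hydroxy-8,5'-bis(3-methylbut-2-enyl)-7-(triisopropylsilyloxy)flavanone | CC(C)=CCc1cc([C@@H]2CC(=O)c3ccc(O[Si](C(C)C)(C(C)C)C(C)C)c(CC=C(C)C)c3O2)cc(O[Si](C)(C)C(C)(C)C)c1O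
F5 | step 9 | racemic 3'-(tert-butyldimethylsilyloxy)-7,4'-bis(2-methylbut-3-en-2-yloxy)flavanone | C=CC(C)(C)Oc1ccc(C2CC(=O)c3ccc(OC(C)(C)C=C)cc3O2)cc1O[Si](C)(C)C(C)(C)C
F6 | step 9 | (2R,4R)-3'-(tert-butyldimethylsilyloxy)-7,4'-bis(2-methylbut-3-en-2-yloxy)flavan-4-ol (2,4-cis) | O[C@@H]1C[C@H](c2ccc(OC(C)(C)C=C)c(O[Si](C)(C)C(C)(C)C)c2)Oc2cc(OC(C)(C)C=C)ccc12
F7 | step 5 | catechol (purchased) | Oc1ccccc1O
F8 | step 5 | 2-(tert-butyldimethylsilyloxy)phenol | CC(C)(C)[Si](C)(C)Oc1ccccc1O
F9 | step 5 | 4-bromo-2-(tert-butyldimethylsilyloxy)phenol | CC(C)(C)[Si](C)(C)Oc1cc(Br)ccc1O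
F10 | step 5 | 2-methylbut-3-en-2-ol (purchased) | CC(C)(O)C=C
F11 | step 5 | 2-methylbut-3-en-2-yl 2,2,2-trichloroacetimidate | CC(C)(C=C)OC(=N)C(Cl)(Cl)Cl
F12 | step 11 | (2S)-3'-hydroxy-7,4'-bis(2-methylbut-3-en-2-yloxy)flavanone | C=CC(C)(C)Oc1ccc([C@@H]2CC(=O)c3ccc(OC(C)(C)C=C)cc3O2)cc1O
A1 | alternative 1 | (2S,4S)-2-[3,4-bis(methoxymethoxy)-5-(3-methylbut-2-enyl)phenyl]-7-(methoxymethoxy)-8-(3-methylbut-2-enyl)chroman-4-ol | O[C@H]1C[C@@H](c2cc(CC=C(C)C)c(OCOC)c(OCOC)c2)Oc2c(CC=C(C)C)c(OCOC)ccc12
A2 | alternative 1 | (1S,3S)-1-[2-bromo-4-(methoxymethoxy)-3-(3-methylbut-2-enyl)phenyl]-3-[3,4-bis(methoxymethoxy)-5-(3-methylbut-2-enyl)phenyl]propane-1,3-diol | O[C@@H](C[C@H](O)c1cc(CC=C(C)C)c(OCOC)c(OCOC)c1)c1ccc(OCOC)c(CC=C(C)C)c1Br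
A3 | alternative 2 | (2S)-3',4'-diacetoxy-8,5'-bis(3-methylbut-2-enyl)-7-(triisopropylsilyloxy)flavanone | CC(C)=CCc1cc([C@@H]2CC(=O)c3ccc(O[Si](C(C)C)(C(C)C)C(C)C)c(CC=C(C)C)c3O2)cc(OC(C)=O)c1OC(C)=O
A4 | alternative 2 | (3S)-3-[3,4-diacetoxy-5-(3-methylbut-2-enyl)phenyl]-3-[2-(3-methylbut-2-enyl)-3-(triisopropylsilyloxy)phenoxy]propanoic acid | OC(=O)C[C@H](Oc1cccc(O[Si](C(C)C)(C(C)C)C(C)C)c1CC=C(C)C)c1cc(CC=C(C)C)c(OC(C)=O)c(OC(C)=O)c1
A5 | alternative 2 | (3S)-3-[3,4-diacetoxy-5-(3-methylbut-2-enyl)phenyl]-3-[2-(3-methylbut-2-enyl)-3-(triisopropylsilyloxy)phenoxy]propanoyl chloride | ClC(=O)C[C@H](Oc1cccc(O[Si](C(C)C)(C(C)C)C(C)C)c1CC=C(C)C)c1cc(CC=C(C)C)c(OC(C)=O)c(OC(C)=O)c1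
A6 | alternative 3 | (2S,4S)-2-[3,4-bis(tert-butyldimethylsilyloxy)-5-(3-methylbut-2-enyl)phenyl]-4-methoxy-8-(3-methylbut-2-enyl)-7-(triisopropylsilyloxy)chroman (2,4-cis) | CO[C@H]1C[C@@H](c2cc(CC=C(C)C)c(O[Si](C)(C)C(C)(C)C)c(O[Si](C)(C)C(C)(C)C)c2)Oc2c(CC=C(C)C)c(O[Si](C(C)C)(C(C)C)C(C)C)ccc12
A7 | alternative 3 | 6-(dimethoxymethyl)-2-(3-methylbut-2-enyl)-3-(triisopropylsilyloxy)phenol | COC(OC)c1ccc(O[Si](C(C)C)(C(C)C)C(C)C)c(CC=C(C)C)c1O
A8 | alternative 3 | 1,2-bis(tert-butyldimethylsilyloxy)-3-(3-methylbut-2-enyl)-5-vinylbenzene | C=Cc1cc(CC=C(C)C)c(O[Si](C)(C)C(C)(C)C)c(O[Si](C)(C)C(C)(C)C)c1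
A9 | alternative 3 | 6-(methoxymethylidene)-2-(3-methylbut-2-enyl)-3-(triisopropylsilyloxy)cyclohexa-2,4-dien-1-one | COC=C1C=CC(O[Si](C(C)C)(C(C)C)C(C)C)=C(CC=C(C)C)C1=O
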